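**Retrosynthetic overview**
1. The hydroquinone is carried as its dimethyl ether and the side-chain ketone as a secondary alcohol; the last two steps (oxidative demethylation to the quinone, then alcohol oxidation with reductive work-up) release the target.
2. The (E)-γ-hydroxy enone comes from a methyl ketone and 2-hydroxy-2-methylpropanal by aldol condensation.
3. The (Z)-trisubstituted alkene and the adjacent C–C bond come from allylboration of a keto aldehyde with an α-substituted methallyl boronate, itself made from 2,6-dimethylphenol by functionalising one of its two equivalent methyl groups.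
4. The keto aldehyde with both quaternary centres comes from a De Mayo sequence: [2+2] photocycloaddition of symmetric 1,2-dimethylcyclopentene with a chiral dioxinone, then reductive retro-aldol opening.
5. Ring order: the arene and the cyclopentane are bought; a cyclobutane (fused to the dioxanone) is formed in the key step and opened in the next; the arene passes through a quinone at the end.

Assumption: enantiopure 2-tert-butyl-6-methyl-4H-1,3-dioxin-4-one, 1,2-dimethylcyclopentene and 2-hydroxy-2-methylpropanal (sold as monomer/dimer) are taken as purchasable.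

**Step 1**
Reactants: 1 2,6-dimethylphenol
Product: 2 2,6-dimethylcyclohexa-2,5-diene-1,4-dione
Conditions: O2 (1 atm), Co(C16H14N2O2) [Co(salen), divalent cobalt, 5 mol %], DMF, 25 °C
Reagents that add atoms: dioxygen, O=O
Why: Cobalt–salen catalysed aerobic para-oxidation of a 2,6-disubstituted phenol (phenol-to-p-quinone oxidation) works because both ortho positions are blocked and the para position is free.

**Step 2**
Reactants: 2 2,6-dimethylcyclohexa-2,5-diene-1,4-dione
Product: 4 2,5-dimethoxy-1,3-dimethylbenzene, via hydroquinone 3 (not isolated)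
Conditions: Na2S2O4, THF/H2O, 25 °C; then NaOH (aq), (CH3O)2SO2, Bu4NBr (cat.), 25 °C, N2
Reagents that add atoms: dimethyl sulfate, COS(=O)(=O)OC
Why: Reductive methylation, in which dithionite reduces the quinone and the hydroquinone dianion is O-methylated twice under phase-transfer Williamson conditions before it can re-oxidise.

**Step 3**
Reactants: 4 2,5-dimethoxy-1,3-dimethylbenzene
Product: 6 2-[(2,5-dimethoxy-3-methylphenyl)methyl]-4,4,5,5-tetramethyl-1,3,2-dioxaborolane, via benzylpotassium 5 (not isolated)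
Conditions: n-BuLi, KOtBu, 2,2,6,6-tetramethylpiperidine (1 equiv each), THF, −78 °C; then 2-isopropoxy-4,4,5,5-tetramethyl-1,3,2-dioxaborolane, −78 °C → 25 °C; then H2O
Reagents that add atoms: 2-isopropoxy-4,4,5,5-tetramethyl-1,3,2-dioxaborolane, CC(C)OB1OC(C)(C)C(C)(C)O1
Why: Lateral (benzylic) metalation with the n-BuLi/KOtBu/amine mixed-metal base, in which the amine shuttles any ring-metalated species to the more stable benzylic anion, followed by electrophilic borylation, functionalises one of the two equivalent methyl groups when one equivalent of base is used.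

**Step 4**
Reactants: 6 2-[(2,5-dimethoxy-3-methylphenyl)methyl]-4,4,5,5-tetramethyl-1,3,2-dioxaborolane; 7 isopropenylmagnesium bromide
Product: 9 2-[1-(2,5-dimethoxy-3-methylphenyl)-3-methylbut-3-en-2-yl]-4,4,5,5-tetramethyl-1,3,2-dioxaborolane (racemic), via alpha-chloro boronic ester 8 (not isolated)
Conditions: CH2Cl2, n-BuLi, THF, −100 °C; add 6, −100 °C → 25 °C; then 7, −78 °C → 25 °C
Reagents that add atoms: dichloromethyllithium (made in the flask from dichloromethane, ClCCl, and n-BuLi), [Li]C(Cl)Cl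
Why: Matteson homologation, in which two successive boron-ate 1,2-migrations (benzyl, then isopropenyl) each displace chloride and give the α-substituted methallyl boronate regiospecifically; the new boron-bearing stereocentre is racemic and is lost in step 7.

**Step 5 (key step)**
Reactants: 10 1,2-dimethylcyclopent-1-ene; 11 2-tert-butyl-6-methyl-4H-1,3-dioxin-4-one (one enantiomer, of the sense that gives 12)
Product: 12 (1S,2S,6S,7S)-9-tert-butyl-2,6,7-trimethyl-8,10-dioxatricyclo[5.4.0.0(2,6)]undecan-11-one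
Conditions: hν (300 nm, Pyrex), 10 (8 equiv), MeCN/acetone 9:1, −20 °C; chromatography/crystallisation
Reagents that add atoms: none
Why: De Mayo-type enone–alkene [2+2] photocycloaddition, in which the excited dioxinone adds across the tetrasubstituted alkene to give a cis-fused cyclobutane so that both methyl-bearing quaternary carbons are formed cis in one step; attack on the dioxinone face anti to the tert-butyl group in the cis-anti-cis mode gives the (2S,6S) configuration with 11 of the required handedness, and all other adducts are diastereomers that are removed at this stage.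

**Step 6**
Reactants: 12 (1S,2S,6S,7S)-9-tert-butyl-2,6,7-trimethyl-8,10-dioxatricyclo[5.4.0.0(2,6)]undecan-11-one
Product: 14 2-[(1S,2S)-2-acetyl-1,2-dimethylcyclopentyl]acetaldehyde, via cyclobutanol aldehyde 13 (not isolated)
Conditions: i-Bu2AlH (1.1 equiv), CH2Cl2, −78 °C; aq. KNaC4H4O6; then Et3N (cat.), CH2Cl2, 0 °C; used crude
Reagents that add atoms: none
Why: Partial reduction of the dioxanone carbonyl unmasks the β-hydroxy aldehyde with loss of pivalaldehyde, and strain-driven retro-aldol cleavage of the cyclobutanol (the De Mayo fragmentation) gives the 1,5-keto aldehyde without touching the two quaternary stereocentres.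

**Step 7**
Reactants: 14 2-[(1S,2S)-2-acetyl-1,2-dimethylcyclopentyl]acetaldehyde; 9 2-[1-(2,5-dimethoxy-3-methylphenyl)-3-methylbut-3-en-2-yl]-4,4,5,5-tetramethyl-1,3,2-dioxaborolane (racemic, 2 equiv)
Product: 15 1-[(1S,2S)-2-[(4Z)-6-(2,5-dimethoxy-3-methylphenyl)-2-hydroxy-4-methylhex-4-en-1-yl]-1,2-dimethylcyclopentyl]ethan-1-one (both carbinol epimers)
Conditions: toluene, 60 °C, 36 h; then H2O, silica gel
Reagents that add atoms: none
Why: Aldehyde-selective allylboration through a chair six-membered transition state, in which the α-(arylmethyl) group sits pseudo-axial to avoid the pinacol methyls and A(1,2) strain with the 2-methyl group, so allyl transposition gives the (Z)-trisubstituted alkene; the carbinol centre forms as a mixture that is oxidised away in step 10.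

**Step 8**
Reactants: 15 1-[(1S,2S)-2-[(4Z)-6-(2,5-dimethoxy-3-methylphenyl)-2-hydroxy-4-methylhex-4-en-1-yl]-1,2-dimethylcyclopentyl]ethan-1-one; 16 2-hydroxy-2-methylpropanal (3 equiv)
Product: 18 (2E)-1-[(1S,2S)-2-[(4Z)-6-(2,5-dimethoxy-3-methylphenyl)-2-hydroxy-4-methylhex-4-en-1-yl]-1,2-dimethylcyclopentyl]-4-hydroxy-4-methylpent-2-en-1-one, via aldol adduct 17 (not isolated)
Conditions: NaOH (aq, 2 M, cat.), EtOH, 0 → 25 °C, N2
Reagents that add atoms: none
Why: Claisen–Schmidt crossed aldol condensation, in which the methyl group is the only enolisable position of the ketone and the aldehyde has no α-hydrogen, and E1cB dehydration of the aldol adduct gives the conjugated (E)-enone.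

**Step 9**
Reactants: 18 (2E)-1-[(1S,2S)-2-[(4Z)-6-(2,5-dimethoxy-3-methylphenyl)-2-hydroxy-4-methylhex-4-en-1-yl]-1,2-dimethylcyclopentyl]-4-hydroxy-4-methylpent-2-en-1-one
Product: 19 2-[(2Z)-5-hydroxy-6-[(1S,2S)-2-[(2E)-4-hydroxy-4-methylpent-2-enoyl]-1,2-dimethylcyclopentyl]-3-methylhex-2-en-1-yl]-6-methylcyclohexa-2,5-diene-1,4-dione
Conditions: (NH4)2Ce(NO3)6 (2.5 equiv), MeCN/H2O 2:1, 0 °C, 15 min
Reagents that add atoms: water, O
Why: Oxidative demethylation of a 1,4-dimethoxyarene by tetravalent cerium gives the p-quinone while the alcohols, the enone and the trisubstituted alkene survive the short cold exposure, and the acid-sensitive 1,5-diketone is not yet present.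

**Step 10**
Reactants: 19 2-[(2Z)-5-hydroxy-6-[(1S,2S)-2-[(2E)-4-hydroxy-4-methylpent-2-enoyl]-1,2-dimethylcyclopentyl]-3-methylhex-2-en-1-yl]-6-methylcyclohexa-2,5-diene-1,4-dione
Product: 21 2-[(2Z)-6-[(1S,2S)-2-[(2E)-4-hydroxy-4-methylpent-2-enoyl]-1,2-dimethylcyclopentyl]-3-methyl-5-oxohex-2-en-1-yl]-6-methylbenzene-1,4-diol, via quinone ketone 20 (not isolated)
Conditions: Dess–Martin periodinane (1.5 equiv), NaHCO3, CH2Cl2, 0 → 25 °C; then aq. Na2S2O4, EtOAc, 25 °C
Reagents that add atoms: none
Why: Buffered Dess–Martin oxidation converts only the secondary alcohol (the tertiary one is inert) without moving the β,γ-alkene into conjugation, and the dithionite work-up reduces the quinone to the hydroquinone under neutral conditions, so the base- and acid-sensitive 1,5-diketone is never exposed to either.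

**Compound list**
1 | 2,6-dimethylphenol | Cc1cccc(C)c1O | starting material
2 | 2,6-dimethylcyclohexa-2,5-diene-1,4-dione | CC1=CC(=O)C=C(C)C1=O | intermediate
3 | 2,6-dimethylbenzene-1,4-diol | Cc1cc(O)cc(C)c1O | intermediate (not isolated)
4 | 2,5-dimethoxy-1,3-dimethylbenzene | COc1cc(C)c(OC)c(C)c1 | intermediate
5 | (2,5-dimethoxy-3-methylbenzyl)potassium | [K]Cc1cc(OC)cc(C)c1OC | intermediate (not isolated)
6 | 2-[(2,5-dimethoxy-3-methylphenyl)methyl]-4,4,5,5-tetramethyl-1,3,2-dioxaborolane | COc1cc(C)c(OC)c(CB2OC(C)(C)C(C)(C)O2)c1 | intermediate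
7 | isopropenylmagnesium bromide | CC(=C)[Mg]Br | starting material
8 | 2-[1-chloro-2-(2,5-dimethoxy-3-methylphenyl)ethyl]-4,4,5,5-tetramethyl-1,3,2-dioxaborolane (racemic) | COc1cc(C)c(OC)c(CC(Cl)B2OC(C)(C)C(C)(C)O2)c1 | intermediate (not isolated)
9 | 2-[1-(2,5-dimethoxy-3-methylphenyl)-3-methylbut-3-en-2-yl]-4,4,5,5-tetramethyl-1,3,2-dioxaborolane (racemic) | COc1cc(C)c(OC)c(CC(C(C)=C)B2OC(C)(C)C(C)(C)O2)c1 | intermediate
10 | 1,2-dimethylcyclopent-1-ene | CC1=C(C)CCC1 | starting material
11 | 2-tert-butyl-6-methyl-4H-1,3-dioxin-4-one (one enantiomer; hand of the acetal centre not drawn here or in 12) | CC1=CC(=O)OC(O1)C(C)(C)C | starting material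
12 | (1S,2S,6S,7S)-9-tert-butyl-2,6,7-trimethyl-8,10-dioxatricyclo[5.4.0.0(2,6)]undecan-11-one | O=C1OC(C(C)(C)C)O[C@@]2(C)[C@@H]1[C@]3(C)CCC[C@]23C | intermediate
13 | (1S,5S,6S,7S)-7-hydroxy-1,5,7-trimethylbicyclo[3.2.0]heptane-6-carbaldehyde | O[C@@]1(C)[C@@H](C=O)[C@]2(C)CCC[C@]12C | intermediate (not isolated)
14 | 2-[(1S,2S)-2-acetyl-1,2-dimethylcyclopentyl]acetaldehyde | O=CC[C@]1(C)CCC[C@]1(C)C(C)=O | intermediate
15 | 1-[(1S,2S)-2-[(4Z)-6-(2,5-dimethoxy-3-methylphenyl)-2-hydroxy-4-methylhex-4-en-1-yl]-1,2-dimethylcyclopentyl]ethan-1-one (both carbinol epimers) | C/C(=C/Cc1cc(OC)cc(C)c1OC)CC(O)C[C@]1(C)CCC[C@]1(C)C(C)=O | intermediate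
16 | 2-hydroxy-2-methylpropanal | CC(C)(O)C=O | starting material
17 | 1-[(1S,2S)-2-[(4Z)-6-(2,5-dimethoxy-3-methylphenyl)-2-hydroxy-4-methylhex-4-en-1-yl]-1,2-dimethylcyclopentyl]-3,4-dihydroxy-4-methylpentan-1-one | C/C(=C/Cc1cc(OC)cc(C)c1OC)CC(O)C[C@]1(C)CCC[C@]1(C)C(=O)CC(O)C(C)(C)O | intermediate (not isolated)
18 | (2E)-1-[(1S,2S)-2-[(4Z)-6-(2,5-dimethoxy-3-methylphenyl)-2-hydroxy-4-methylhex-4-en-1-yl]-1,2-dimethylcyclopentyl]-4-hydroxy-4-methylpent-2-en-1-one | C/C(=C/Cc1cc(OC)cc(C)c1OC)CC(O)C[C@]1(C)CCC[C@]1(C)C(=O)/C=C/C(C)(C)O | intermediate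
19 | 2-[(2Z)-5-hydroxy-6-[(1S,2S)-2-[(2E)-4-hydroxy-4-methylpent-2-enoyl]-1,2-dimethylcyclopentyl]-3-methylhex-2-en-1-yl]-6-methylcyclohexa-2,5-diene-1,4-dione | C/C(=C/CC1=CC(=O)C=C(C)C1=O)CC(O)C[C@]1(C)CCC[C@]1(C)C(=O)/C=C/C(C)(C)O | intermediate
20 | 2-[(2Z)-6-[(1S,2S)-2-[(2E)-4-hydroxy-4-methylpent-2-enoyl]-1,2-dimethylcyclopentyl]-3-methyl-5-oxohex-2-en-1-yl]-6-methylcyclohexa-2,5-diene-1,4-dione | C/C(=C/CC1=CC(=O)C=C(C)C1=O)CC(=O)C[C@]1(C)CCC[C@]1(C)C(=O)/C=C/C(C)(C)O | intermediate (not isolated)
21 | 2-[(2Z)-6-[(1S,2S)-2-[(2E)-4-hydroxy-4-methylpent-2-enoyl]-1,2-dimethylcyclopentyl]-3-methyl-5-oxohex-2-en-1-yl]-6-methylbenzene-1,4-diol | C/C(=C/Cc1cc(O)cc(C)c1O)CC(=O)C[C@]1(C)CCC[C@]1(C)C(=O)/C=C/C(C)(C)O | target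

**Step count and risks**
Total steps: 10. Longest linear sequence: 8 (steps 1–4, then 7–10); the core branch is steps 5–6.

Most likely to fail, first: step 5. The photocycloaddition itself is reliable, but the facial preference on the dioxinone and the cis-anti-cis preference with this tetrasubstituted alkene are expected, not measured, and the yield of pure 12 may be low. The fallback gives up auxiliary control in favour of a classical resolution, so it depends on neither preference. It sets out from 10, which is irradiated with achiral 2,2,6-trimethyl-4H-1,3-dioxin-4-one to give the racemic cis-fused photoadduct F1 (every cis,cis adduct converges to the same racemate, so the approach mode no longer matters). Aqueous NaOH then opens and retro-aldolises F1 to the keto acid, which is resolved by crystallisation of its 1-phenylethylammonium salt to give 2-[(1S,2S)-2-acetyl-1,2-dimethylcyclopentyl]acetic acid F2. Acid-selective reduction with BH3·SMe2 gives 1-[(1S,2S)-2-(2-hydroxyethyl)-1,2-dimethylcyclopentyl]ethan-1-one F3, and Dess–Martin oxidation returns to the route at 14.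

Second: step 7. The hindered α-substituted methallyl boronate may react slowly with the neopentyl-type aldehyde, and the Z:E ratio rests on transition-state arguments. The fallback fixes the alkene geometry before the coupling. It sets out from 4, which is metalated as in step 3 and quenched with DMF to give 2-(2,5-dimethoxy-3-methylphenyl)acetaldehyde F4. Still–Gennari olefination with (CF3CH2O)2P(O)CH(CH3)CO2CH3, KN(SiMe3)2 and 18-crown-6 gives methyl (2Z)-4-(2,5-dimethoxy-3-methylphenyl)-2-methylbut-2-enoate F5. Reduction with i-Bu2AlH gives (2Z)-4-(2,5-dimethoxy-3-methylphenyl)-2-methylbut-2-en-1-ol F6, and PPh3/CCl4 gives 1-[(2Z)-4-chloro-3-methylbut-2-en-1-yl]-2,5-dimethoxy-3-methylbenzene F7. Activated barium (BaI2 reduced with lithium biphenylide) at −78 °C gives the geometry-retaining [(2Z)-4-(2,5-dimethoxy-3-methylphenyl)-2-methylbut-2-en-1-yl]barium chloride F8, which adds to the aldehyde of 14 through its α-carbon and comes back to the route at 15.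

Third: step 8. Under hydroxide, 2-hydroxy-2-methylpropanal can undergo α-ketol rearrangement or Cannizzaro loss faster than it condenses with the hindered methyl ketone. The fallback builds the enone by metathesis instead of aldol chemistry. It sets out from 15, which is α-methylenated (paraformaldehyde, N-methylanilinium trifluoroacetate, THF, reflux) to give the vinyl ketone 1-[(1S,2S)-2-[(4Z)-6-(2,5-dimethoxy-3-methylphenyl)-2-hydroxy-4-methylhex-4-en-1-yl]-1,2-dimethylcyclopentyl]prop-2-en-1-one F9. Cross-metathesis of F9 with 2-methylbut-3-en-2-ol (second-generation Hoveyda–Grubbs catalyst, CH2Cl2, 40 °C) gives the (E)-enone and comes back to the route at 18.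

**Further compounds**
F1 | step 5 | racemic cis-fused 2,6,7,9,9-pentamethyl-8,10-dioxatricyclo[5.4.0.0(2,6)]undecan-11-one (relative configuration shown) | O=C1OC(C)(C)O[C@@]2(C)[C@@H]1[C@]3(C)CCC[C@]23C
F2 | step 5 | 2-[(1S,2S)-2-acetyl-1,2-dimethylcyclopentyl]acetic acid (formed as the racemate, then resolved) | OC(=O)C[C@]1(C)CCC[C@]1(C)C(C)=O
F3 | step 5 | 1-[(1S,2S)-2-(2-hydroxyethyl)-1,2-dimethylcyclopentyl]ethan-1-one | OCC[C@]1(C)CCC[C@]1(C)C(C)=O
F4 | step 7 | 2-(2,5-dimethoxy-3-methylphenyl)acetaldehyde | O=CCc1cc(OC)cc(C)c1OC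
F5 | step 7 | methyl (2Z)-4-(2,5-dimethoxy-3-methylphenyl)-2-methylbut-2-enoate | COC(=O)/C(C)=C\Cc1cc(OC)cc(C)c1OC
F6 | step 7 | (2Z)-4-(2,5-dimethoxy-3-methylphenyl)-2-methylbut-2-en-1-ol | OC/C(C)=C\Cc1cc(OC)cc(C)c1OC
F7 | step 7 | 1-[(2Z)-4-chloro-3-methylbut-2-en-1-yl]-2,5-dimethoxy-3-methylbenzene | ClC/C(C)=C\Cc1cc(OC)cc(C)c1OC
F8 | step 7 | [(2Z)-4-(2,5-dimethoxy-3-methylphenyl)-2-methylbut-2-en-1-yl]barium chloride | Cl[Ba]C/C(C)=C\Cc1cc(OC)cc(C)c1OC
F9 | step 8 | 1-[(1S,2S)-2-[(4Z)-6-(2,5-dimethoxy-3-methylphenyl)-2-hydroxy-4-methylhex-4-en-1-yl]-1,2-dimethylcyclopentyl]prop-2-en-1-one | C/C(=C/Cc1cc(OC)cc(C)c1OC)CC(O)C[C@]1(C)CCC[C@]1(C)C(=O)C=C
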